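Cuts, in retrosynthetic order: four O–CH3 protecting bonds are added; then C6–CHO; C3′–CHO and C5′–CHO; C2–C1′ (pyran to ring B); finally O1–C2 and C4–C4a of the pyran ring.
Enabling feature: C2–C3(isopropyl)–C4(isobutyl) is the intact C10 skeleton of the isovaleraldehyde self-condensation enal (C2 = carbonyl carbon, C4 = β-carbon). C4a and the oxygen on C8a are an adjacent C/O nucleophile pair of ring A, that is, of threefold-symmetric phloroglucinol.
Forward: ring A is bought, the pyran ring closes in step 1 as a lactol, ring B is joined to C2 through the oxocarbenium ion, ring B and then ring A are formylated, and the methyl ethers fall last.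
Stereochemistry: C4 comes from the chiral primary amine catalyst, C3 from enamine protonation anti to the new aryl group (3,4-cis), and C2 from arylation on the face opposite both alkyl groups (2,3-trans).
C6 versus C8: ring B is formylated while ring A is silenced as its diacetate. The last formyl group is then delivered ortho to the free 5-OH (C6 only), with 7-OH masked as its methyl ether.

Key step: step 1

Assumption: the commercial quinine-derived 9-amino-9-deoxy-epi-alkaloid is taken to give the 4S series; if the sense of induction is the reverse, the quinidine-derived pseudo-enantiomer takes its place with nothing else changed.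

Step 1
Reactants: 1 phloroglucinol; 2 (E)-2-isopropyl-5-methylhex-2-enal
Product: 4 (3R,4S)-4-isobutyl-3-isopropylchroman-2,5,7-triol as a mixture of anomers, via open-chain aldehyde 3 (not isolated)
Conditions: 1 (3 equiv), 9-amino-9-deoxy-epi-quinine (20 mol %), TFA (30 mol %), THF, 40 °C
Reagents that add atoms: none
Why: The primary ammonium salt condenses with the hindered enal 2 to an iminium ion, a ring carbon of 1 adds to its β-carbon in a Friedel–Crafts step (C4–C4a), the enamine so formed is protonated at C3, and hydrolysis releases aldehyde 3, which an ortho phenol captures (O1–C2). The closest known reactions are the amine-catalysed Friedel–Crafts/hemiacetalisation cascades of naphthols, sesamol and 3,5-dialkoxyphenols with enals to chroman-2-ols, and the activation of α-branched enals toward indoles and thiols by cinchona-derived primary amines. The pyran ring closes by reversible 6-exo-trig addition of the phenol oxygen to the aldehyde, and the lactol is the favoured tautomer. C4 is fixed by the catalyst, which covers one face of the E-iminium ion; C3 is fixed by protonation of the enamine, in the conformer with C4–H in the plane of the double bond, on the face opposite the aryl group (3,4-cis), after which ring closure keeps the α-carbon out of further enamine equilibria; C2 forms as both anomers and is erased in step 3. The step needs 1,4- over 1,2-addition, carbon over oxygen attack and single over multiple alkylation: the α-isopropyl group screens the iminium carbon, the soft ring carbon of 1 prefers the β-position, the equivalence of the three C–H and three O–H sites of 1 leaves no regiochemical choice, and the excess of 1 holds back a second alkylation.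

Step 2
Reactants: 4 (3R,4S)-4-isobutyl-3-isopropylchroman-2,5,7-triol
Product: 5 (3R,4S)-4-isobutyl-3-isopropylchroman-2,5,7-triyl triacetate as a mixture of anomers
Conditions: Ac2O (5 equiv), pyridine, DMAP (cat.), CH2Cl2, 0 °C to rt
Reagents that add atoms: acetic anhydride, CC(=O)OC(C)=O
Why: DMAP-catalysed O-acetylation should trap the dominant lactol tautomer as its anomeric acetate (the leaving group for step 3) and turn both phenols into aryl acetates, which stops ring A from acting as a Friedel–Crafts nucleophile, and the mild cold base should leave C3 and C4 untouched.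

Step 3
Reactants: 5 (3R,4S)-4-isobutyl-3-isopropylchroman-2,5,7-triyl triacetate; 6 1,3,5-trimethoxybenzene
Product: 8 (2R,3R,4S)-4-isobutyl-3-isopropyl-2-(2,4,6-trimethoxyphenyl)chroman-5,7-diyl diacetate, via oxocarbenium ion 7 (not isolated)
Conditions: 6 (3 equiv), BF3·OEt2 (1.5 equiv), CH2Cl2, −78 to −30 °C; H2O
Reagents that add atoms: none
Why: In a Friedel–Crafts C-arylation of an anomeric acetate (the C-aryl glycoside reaction type), the C3 isopropyl and C4 isobutyl groups of 7 lie on the same face, so the arene should bond on the other face and set 2R (2,3-trans, also the more stable arrangement), and any 4H-chromene formed by proton loss should be reprotonated anti to the isobutyl group and re-enter through the same cis cation.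

Step 4
Reactants: 8 (2R,3R,4S)-4-isobutyl-3-isopropyl-2-(2,4,6-trimethoxyphenyl)chroman-5,7-diyl diacetate
Product: 9 (2R,3R,4S)-2-(3,5-diformyl-2,4,6-trimethoxyphenyl)-4-isobutyl-3-isopropylchroman-5,7-diyl diacetate
Conditions: Cl2CHOMe (5 equiv) and TiCl4 (5 equiv) premixed, CH2Cl2, −78 to 0 °C; ice-cold 1 M HCl
Reagents that add atoms: dichloromethyl methyl ether, COC(Cl)Cl; water, O
Why: In this twofold Rieche formylation, known for 1,3,5-trioxygenated arenes, the trimethoxyphenyl ring is by far the most electron-rich arene and has only C3′ and C5′ open, ring A is held back by its acetoxy groups (more so once TiCl4 binds their carbonyls), and a transient opening of C2–O1 can only close back to the 2,3-trans chroman.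

Step 5
Reactants: 9 (2R,3R,4S)-2-(3,5-diformyl-2,4,6-trimethoxyphenyl)-4-isobutyl-3-isopropylchroman-5,7-diyl diacetate
Product: 10 5-[(2R,3R,4S)-5,7-dihydroxy-4-isobutyl-3-isopropylchroman-2-yl]-2,4,6-trimethoxyisophthalaldehyde
Conditions: K2CO3 (cat.), MeOH, 0 °C to rt; aq. NH4Cl
Reagents that add atoms: none
Why: Zemplén-type transesterification should remove the aryl acetates quickly, the hindered non-enolisable aldehydes are inert, no stereocentre is α to a carbonyl, and ring B has no free phenol that could open the pyran ring.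

Step 6
Reactants: 10 5-[(2R,3R,4S)-5,7-dihydroxy-4-isobutyl-3-isopropylchroman-2-yl]-2,4,6-trimethoxyisophthalaldehyde
Product: 11 5-[(2R,3R,4S)-5-hydroxy-4-isobutyl-3-isopropyl-7-methoxychroman-2-yl]-2,4,6-trimethoxyisophthalaldehyde
Conditions: MeI (1.0 equiv), K2CO3 (1.1 equiv), DMF, 0 °C to rt
Reagents that add atoms: iodomethane, CI
Why: In a Williamson etherification with one equivalent of electrophile, the 7-OH lies between two C–H positions while the 5-OH is screened by the branched peri substituent at C4, so the 7-phenoxide should react first.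

Step 7
Reactants: 11 5-[(2R,3R,4S)-5-hydroxy-4-isobutyl-3-isopropyl-7-methoxychroman-2-yl]-2,4,6-trimethoxyisophthalaldehyde
Product: 12 5-[(2R,3R,4S)-6-formyl-5-hydroxy-4-isobutyl-3-isopropyl-7-methoxychroman-2-yl]-2,4,6-trimethoxyisophthalaldehyde
Conditions: MgCl2 (3 equiv), Et3N (6 equiv), (CH2O)n (10 equiv), THF, reflux; 1 M HCl
Reagents that add atoms: paraformaldehyde (reacts as formaldehyde), C=O
Why: In the Casnati–Skattebøl ortho-formylation the magnesium phenoxide passes formaldehyde only to a carbon ortho to the free OH, and for the 5-OH that is C6 alone (the other ortho carbon is C4a), so C8 stays free, ring B has no open position, and a second formaldehyde oxidises the benzylic alkoxide to the aldehyde.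

Step 8
Reactants: 12 5-[(2R,3R,4S)-6-formyl-5-hydroxy-4-isobutyl-3-isopropyl-7-methoxychroman-2-yl]-2,4,6-trimethoxyisophthalaldehyde
Product: 13 5-[(2R,3R,4S)-6-formyl-5,7-dihydroxy-4-isobutyl-3-isopropylchroman-2-yl]-2,4,6-trihydroxyisophthalaldehyde (target)
Conditions: BBr3 (12 equiv), CH2Cl2, −78 °C to rt; ice-water, non-basic work-up
Reagents that add atoms: none
Why: In this boron tribromide aryl methyl ether cleavage all four methoxy groups are ortho to a formyl group, the C2–O1 bond should hold because O1 is para to the 6-formyl group (weakly basic) and a cation at C2 would be destabilised by the boron-bound diformyl ring B, and no stereocentre is touched.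

Compound list
1 | phloroglucinol (benzene-1,3,5-triol) | Oc1cc(O)cc(O)c1 | starting material
2 | (E)-2-isopropyl-5-methylhex-2-enal | CC(C)C/C=C(/C=O)C(C)C | starting material
3 | (2R,3S)-2-isopropyl-5-methyl-3-(2,4,6-trihydroxyphenyl)hexanal (not isolated) | CC(C)C[C@H](c1c(O)cc(O)cc1O)[C@H](C=O)C(C)C | intermediate
4 | (3R,4S)-4-isobutyl-3-isopropylchroman-2,5,7-triol (both anomers) | CC(C)C[C@@H]1c2c(cc(O)cc2O)OC(O)[C@@H]1C(C)C | intermediate
5 | (3R,4S)-4-isobutyl-3-isopropylchroman-2,5,7-triyl triacetate (both anomers) | CC(C)C[C@@H]1c2c(cc(OC(C)=O)cc2OC(C)=O)OC(OC(C)=O)[C@@H]1C(C)C | intermediate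
6 | 1,3,5-trimethoxybenzene | COc1cc(OC)cc(OC)c1 | starting material
7 | (3R,4S)-5,7-diacetoxy-4-isobutyl-3-isopropyl-3,4-dihydrochromenylium, the oxocarbenium ion (not isolated) | CC(C)C[C@@H]1c2c(cc(OC(C)=O)cc2OC(C)=O)[O+]=C[C@@H]1C(C)C | intermediate
8 | (2R,3R,4S)-4-isobutyl-3-isopropyl-2-(2,4,6-trimethoxyphenyl)chroman-5,7-diyl diacetate | CC(C)C[C@@H]1c2c(cc(OC(C)=O)cc2OC(C)=O)O[C@@H](c2c(OC)cc(OC)cc2OC)[C@@H]1C(C)C | intermediate
9 | (2R,3R,4S)-2-(3,5-diformyl-2,4,6-trimethoxyphenyl)-4-isobutyl-3-isopropylchroman-5,7-diyl diacetate | CC(C)C[C@@H]1c2c(cc(OC(C)=O)cc2OC(C)=O)O[C@@H](c2c(OC)c(C=O)c(OC)c(C=O)c2OC)[C@@H]1C(C)C | intermediate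
10 | 5-[(2R,3R,4S)-5,7-dihydroxy-4-isobutyl-3-isopropylchroman-2-yl]-2,4,6-trimethoxyisophthalaldehyde | CC(C)C[C@@H]1c2c(cc(O)cc2O)O[C@@H](c2c(OC)c(C=O)c(OC)c(C=O)c2OC)[C@@H]1C(C)C | intermediate
11 | 5-[(2R,3R,4S)-5-hydroxy-4-isobutyl-3-isopropyl-7-methoxychroman-2-yl]-2,4,6-trimethoxyisophthalaldehyde | CC(C)C[C@@H]1c2c(cc(OC)cc2O)O[C@@H](c2c(OC)c(C=O)c(OC)c(C=O)c2OC)[C@@H]1C(C)C | intermediate
12 | 5-[(2R,3R,4S)-6-formyl-5-hydroxy-4-isobutyl-3-isopropyl-7-methoxychroman-2-yl]-2,4,6-trimethoxyisophthalaldehyde | CC(C)C[C@@H]1c2c(cc(OC)c(C=O)c2O)O[C@@H](c2c(OC)c(C=O)c(OC)c(C=O)c2OC)[C@@H]1C(C)C | intermediate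
13 | 5-[(2R,3R,4S)-6-formyl-5,7-dihydroxy-4-isobutyl-3-isopropylchroman-2-yl]-2,4,6-trihydroxyisophthalaldehyde (CNP0328914.1) | CC(C)C[C@@H]1c2c(cc(O)c(C=O)c2O)O[C@@H](c2c(O)c(C=O)c(O)c(C=O)c2O)[C@@H]1C(C)C | target

Total step count: 8. Longest linear sequence: 8 steps (from 1 and 2 to 13).

Steps most likely to fail

Step 1.
- What may go wrong: the bulky amine may condense too slowly with the α-isopropyl enal, or be tied up by condensation with the keto tautomer of 1. Addition may drift to the carbonyl carbon, facial selectivity may be low, and C3 may epimerise through the enamine before the lactol closes.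
- Fallback, setting out from 1 and 2 and rejoining the route at 8: absolute configuration comes from a resolution, and C3 from protonation of an enol ether.
- 1 and 2 are joined with an unhindered achiral primary ammonium salt (benzylammonium trifluoroacetate, THF, 50 °C) to racemic 4-isobutyl-3-isopropylchroman-2,5,7-triol F1, in which any mixture of C3 epimers is acceptable.
- Acetylation as in step 2 gives 4-isobutyl-3-isopropylchroman-2,5,7-triyl triacetate F2.
- Acid-catalysed loss of acetic acid (p-TsOH cat., toluene, reflux) gives racemic 4-isobutyl-3-isopropyl-4H-chromene-5,7-diyl diacetate F3, whose only stereocentre is C4.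
- Preparative chromatography on a chiral stationary phase gives (S)-4-isobutyl-3-isopropyl-4H-chromene-5,7-diyl diacetate F4.
- Acid-catalysed hydroarylation of this cyclic enol ether with 6 (Tf2NH cat., CH2Cl2, −40 °C) protonates C3 on the face away from the pseudo-axial isobutyl group. This regenerates cation 7 in the 3,4-cis series, and arylation as in step 3 gives 8.

Step 8.
- What may go wrong: the excess Lewis acid may open the benzylic C2–O1 bond. Re-closure through the 5-oxygen would then move the formyl group to the C8 position of the new chroman, and C2 could epimerise. Cleavage of the ethers that lack chelation may also stall.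
- Fallback, setting out from 5 and rejoining at 13: ring B and O7 carry benzyl groups, so the last step is a neutral hydrogenolysis.
- 5 is arylated with commercial 1,3,5-tris(benzyloxy)benzene (BF3·OEt2, as in step 3) to (2R,3R,4S)-2-[2,4,6-tris(benzyloxy)phenyl]-4-isobutyl-3-isopropylchroman-5,7-diyl diacetate F5.
- Twofold formylation with Cl2CHOMe/AgOTf at −78 °C, a Rieche variant that spares benzyl ethers, gives (2R,3R,4S)-2-[2,4,6-tris(benzyloxy)-3,5-diformylphenyl]-4-isobutyl-3-isopropylchroman-5,7-diyl diacetate F6.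
- K2CO3/MeOH gives 2,4,6-tris(benzyloxy)-5-[(2R,3R,4S)-5,7-dihydroxy-4-isobutyl-3-isopropylchroman-2-yl]isophthalaldehyde F7.
- BnBr (1 equiv)/K2CO3 gives 2,4,6-tris(benzyloxy)-5-[(2R,3R,4S)-7-benzyloxy-5-hydroxy-4-isobutyl-3-isopropylchroman-2-yl]isophthalaldehyde F8.
- MgCl2/Et3N/(CH2O)n gives 2,4,6-tris(benzyloxy)-5-[(2R,3R,4S)-7-benzyloxy-6-formyl-5-hydroxy-4-isobutyl-3-isopropylchroman-2-yl]isophthalaldehyde F9.
- H2, Pd/C, EtOAc, stopped after four equivalents of hydrogen, gives 13.

Step 6.
- What may go wrong: discrimination between the two phenols may be too low, with methylation at O5, double methylation or some C-methylation.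
- Fallback, setting out from 10 and rejoining at 13: C8 is blocked, so the phenols need not be told apart.
- Exhaustive methylation (MeI excess, K2CO3, DMF) gives 5-[(2R,3R,4S)-4-isobutyl-3-isopropyl-5,7-dimethoxychroman-2-yl]-2,4,6-trimethoxyisophthalaldehyde F10.
- NBS (CH2Cl2, −20 °C) should brominate C8, giving 5-[(2R,3R,4S)-8-bromo-4-isobutyl-3-isopropyl-5,7-dimethoxychroman-2-yl]-2,4,6-trimethoxyisophthalaldehyde F11. C8 is flanked by the tied-back ring oxygen and is the usual site of attack in 5,7-dialkoxyflavans.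
- Rieche formylation then has only C6 left and gives 5-[(2R,3R,4S)-8-bromo-6-formyl-4-isobutyl-3-isopropyl-5,7-dimethoxychroman-2-yl]-2,4,6-trimethoxyisophthalaldehyde F12.
- Palladium-catalysed formate reduction (Pd(OAc)2, PPh3, HCO2H, Et3N, DMF) removes the bromine to give 5-[(2R,3R,4S)-6-formyl-4-isobutyl-3-isopropyl-5,7-dimethoxychroman-2-yl]-2,4,6-trimethoxyisophthalaldehyde F13.
- BBr3 as in step 8 cleaves all five methyl ethers to 13.

Further compounds
F1 | step 1 | racemic 4-isobutyl-3-isopropylchroman-2,5,7-triol (C3 epimers, anomers) | CC(C)CC1c2c(cc(O)cc2O)OC(O)C1C(C)C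
F2 | step 1 | racemic 4-isobutyl-3-isopropylchroman-2,5,7-triyl triacetate (C3 epimers, anomers) | CC(C)CC1c2c(cc(OC(C)=O)cc2OC(C)=O)OC(OC(C)=O)C1C(C)C
F3 | step 1 | racemic 4-isobutyl-3-isopropyl-4H-chromene-5,7-diyl diacetate | CC(C)CC1c2c(cc(OC(C)=O)cc2OC(C)=O)OC=C1C(C)C
F4 | step 1 | (S)-4-isobutyl-3-isopropyl-4H-chromene-5,7-diyl diacetate | CC(C)C[C@@H]1c2c(cc(OC(C)=O)cc2OC(C)=O)OC=C1C(C)C
F5 | step 8 | (2R,3R,4S)-2-[2,4,6-tris(benzyloxy)phenyl]-4-isobutyl-3-isopropylchroman-5,7-diyl diacetate | CC(C)C[C@@H]1c2c(cc(OC(C)=O)cc2OC(C)=O)O[C@@H](c2c(OCc3ccccc3)cc(OCc3ccccc3)cc2OCc2ccccc2)[C@@H]1C(C)C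
F6 | step 8 | (2R,3R,4S)-2-[2,4,6-tris(benzyloxy)-3,5-diformylphenyl]-4-isobutyl-3-isopropylchroman-5,7-diyl diacetate | CC(C)C[C@@H]1c2c(cc(OC(C)=O)cc2OC(C)=O)O[C@@H](c2c(OCc3ccccc3)c(C=O)c(OCc3ccccc3)c(C=O)c2OCc2ccccc2)[C@@H]1C(C)C
F7 | step 8 | 2,4,6-tris(benzyloxy)-5-[(2R,3R,4S)-5,7-dihydroxy-4-isobutyl-3-isopropylchroman-2-yl]isophthalaldehyde | CC(C)C[C@@H]1c2c(cc(O)cc2O)O[C@@H](c2c(OCc3ccccc3)c(C=O)c(OCc3ccccc3)c(C=O)c2OCc2ccccc2)[C@@H]1C(C)C
F8 | step 8 | 2,4,6-tris(benzyloxy)-5-[(2R,3R,4S)-7-benzyloxy-5-hydroxy-4-isobutyl-3-isopropylchroman-2-yl]isophthalaldehyde | CC(C)C[C@@H]1c2c(cc(OCc3ccccc3)cc2O)O[C@@H](c2c(OCc3ccccc3)c(C=O)c(OCc3ccccc3)c(C=O)c2OCc2ccccc2)[C@@H]1C(C)C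
F9 | step 8 | 2,4,6-tris(benzyloxy)-5-[(2R,3R,4S)-7-benzyloxy-6-formyl-5-hydroxy-4-isobutyl-3-isopropylchroman-2-yl]isophthalaldehyde | CC(C)C[C@@H]1c2c(cc(OCc3ccccc3)c(C=O)c2O)O[C@@H](c2c(OCc3ccccc3)c(C=O)c(OCc3ccccc3)c(C=O)c2OCc2ccccc2)[C@@H]1C(C)C
F10 | step 6 | 5-[(2R,3R,4S)-4-isobutyl-3-isopropyl-5,7-dimethoxychroman-2-yl]-2,4,6-trimethoxyisophthalaldehyde | CC(C)C[C@@H]1c2c(cc(OC)cc2OC)O[C@@H](c2c(OC)c(C=O)c(OC)c(C=O)c2OC)[C@@H]1C(C)C
F11 | step 6 | 5-[(2R,3R,4S)-8-bromo-4-isobutyl-3-isopropyl-5,7-dimethoxychroman-2-yl]-2,4,6-trimethoxyisophthalaldehyde | CC(C)C[C@@H]1c2c(c(Br)c(OC)cc2OC)O[C@@H](c2c(OC)c(C=O)c(OC)c(C=O)c2OC)[C@@H]1C(C)C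
F12 | step 6 | 5-[(2R,3R,4S)-8-bromo-6-formyl-4-isobutyl-3-isopropyl-5,7-dimethoxychroman-2-yl]-2,4,6-trimethoxyisophthalaldehyde | CC(C)C[C@@H]1c2c(c(Br)c(OC)c(C=O)c2OC)O[C@@H](c2c(OC)c(C=O)c(OC)c(C=O)c2OC)[C@@H]1C(C)C
F13 | step 6 | 5-[(2R,3R,4S)-6-formyl-4-isobutyl-3-isopropyl-5,7-dimethoxychroman-2-yl]-2,4,6-trimethoxyisophthalaldehyde | CC(C)C[C@@H]1c2c(cc(OC)c(C=O)c2OC)O[C@@H](c2c(OC)c(C=O)c(OC)c(C=O)c2OC)[C@@H]1C(C)C
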